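Everything rests on disconnecting the C2–C3 bond of ring B. There an ester-bearing sp3 carbon (C2) adjoins the α-carbon (C3) of the acrylate unit C3=C4 that is conjugated with ring A, so a C2 enolate can be coupled on palladium with a C3 vinyl bromide lying cis to the arene. This one operation closes ring B, forms the only new skeletal bond and creates C2, which settles trans under control of C1. The precursor is a (3R)-3,3-diarylpropanoate whose ring A carries an ortho (Z)-α-bromoacrylate arm; ring A is benzylated, ring C is an acetonide and both esters are tert-butyl. The pyranone is made afterwards, by extradiol cleavage of ring C.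

Key step: step 5

Remarks before the steps

- Locants: C1–C8a are those of the 1,2-dihydronaphthalene of the target. Ring A is the benzo ring, ring B the dihydro ring, ring C the pendant catechol ring (primed locants) that becomes the pyranone.
- Structure check: the target is (1R,2S), with the C1 pyranyl and C2 carboxyl groups trans. C1 of the precursor is R with the same spatial arrangement, and the bromoalkene must be Z (bromine cis to ring A).
- Esters: both are tert-butyl. This ester class gives clean metal enolates, and acid rather than hydroxide removes it from the base-sensitive dihydronaphthalene.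
- Phenol protection: ring C is an isopropylidene ketal that falls in the same acid step. Ring A carries benzyl ethers, which survive that step, keep ring A out of the ring-cleavage step and leave at the end under BCl3 at low temperature. Aryl methyl ethers would need BBr3 in the presence of the pyranone.
- Nucleophile: the C2 enolate is a zinc enolate. A free lithium enolate could add to C4 of the bromoacrylate (indane formation) or eliminate HBr before palladium intervenes.
- Oxidation level: an extradiol dioxygenase by itself stops at the ring-opened semialdehyde, so step 7 includes the dehydrogenation of the cyclic hemiacetal that the pyranone requires.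
- Assumption: the benzylated bromoaldehyde, the acetonide-protected boronic acid and the tert-butyl ester ylide are taken as catalogue compounds.

Step 1
Reactants: 1 4,5-bis(benzyloxy)-2-bromobenzaldehyde
Product: 2 1,2-bis(benzyloxy)-4-bromo-5-(dimethoxymethyl)benzene
Conditions: HC(OMe)3, p-TsOH·H2O (cat.), MeOH, rt; Et3N quench
Reagents that add atoms: trimethyl orthoformate, COC(OC)OC; methanol, CO
Why: Acid-catalysed acetalisation, driven by the orthoformate as water scavenger, masks the formyl group, which in step 3 would otherwise be arylated or would trap the rhodium enolate by aldol closure; the benzyl ethers and the aryl bromide are inert.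

Step 2
Reactants: 2 1,2-bis(benzyloxy)-4-bromo-5-(dimethoxymethyl)benzene; 3 tert-butyl acrylate
Product: 4 tert-butyl (E)-3-[4,5-bis(benzyloxy)-2-(dimethoxymethyl)phenyl]prop-2-enoate
Conditions: Pd(OAc)2 (5 mol%), P(o-tol)3 (10 mol%), K2CO3, Bu4NBr, DMF, 100 °C
Reagents that add atoms: none
Why: Mizoroki–Heck reaction, in which the arylpalladium bromide adds syn across the acrylate and syn β-hydride elimination gives the (E)-cinnamate; the tert-butyl ester resists attack in the later enolate step and is removed by acid instead of base.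

Step 3
Reactants: 4 tert-butyl (E)-3-[4,5-bis(benzyloxy)-2-(dimethoxymethyl)phenyl]prop-2-enoate; 5 (2,2-dimethyl-1,3-benzodioxol-5-yl)boronic acid
Product: 7 tert-butyl (3R)-3-[4,5-bis(benzyloxy)-2-formylphenyl]-3-(2,2-dimethyl-1,3-benzodioxol-5-yl)propanoate, via dimethyl acetal adduct 6 (not isolated)
Conditions: [RhCl(C2H4)2]2 (1.5 mol%), 2,5-diphenylbicyclo[2.2.2]octa-2,5-diene (single enantiomer, 3.3 mol%), KOH (10 mol%), dioxane/H2O 10:1, 50 °C; then 0.5 M HCl, THF, rt
Reagents that add atoms: water, O
Why: Hayashi–Miyaura rhodium-catalysed asymmetric conjugate addition, in which the arylrhodium species formed by transmetalation from boron inserts the enoate inside the chiral diene pocket; the ligand antipode is the one that delivers the aryl group to the si face of C3 of 4 and so sets the future C1 as R (to be confirmed on 7), water protonates the rhodium enolate, and the dilute acid work-up then hydrolyses only the dimethyl acetal.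

Step 4
Reactants: 7 tert-butyl (3R)-3-[4,5-bis(benzyloxy)-2-formylphenyl]-3-(2,2-dimethyl-1,3-benzodioxol-5-yl)propanoate; 8 tert-butyl 2-(triphenyl-λ5-phosphanylidene)acetate
Product: 10 tert-butyl (3R)-3-{4,5-bis(benzyloxy)-2-[(Z)-2-bromo-3-tert-butoxy-3-oxoprop-1-enyl]phenyl}-3-(2,2-dimethyl-1,3-benzodioxol-5-yl)propanoate, via bromo ylide 9 (not isolated)
Conditions: 8, NBS (0.97 equiv per 8), CH2Cl2, −20 °C; then 7, rt → 40 °C
Reagents that add atoms: N-bromosuccinimide, O=C1CCC(=O)N1Br
Why: Wittig olefination with the ester-stabilised α-bromo ylide, made in the flask by bromination of 8, places the ester trans to the aryl group and hence gives mainly the (Z)-α-bromocinnamate with bromine cis to ring A; the slight deficit of NBS leaves no free brominating agent for the electron-rich arenes.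

Step 5
Reactants: 10 tert-butyl (3R)-3-{4,5-bis(benzyloxy)-2-[(Z)-2-bromo-3-tert-butoxy-3-oxoprop-1-enyl]phenyl}-3-(2,2-dimethyl-1,3-benzodioxol-5-yl)propanoate
Product: 13 di-tert-butyl (1R,2S)-6,7-bis(benzyloxy)-1-(2,2-dimethyl-1,3-benzodioxol-5-yl)-1,2-dihydronaphthalene-2,3-dicarboxylate, via zinc enolate 11 (not isolated), via cis diester 12 (not isolated)
Conditions: TMPZnCl·LiCl (TMP = 2,2,6,6-tetramethylpiperidide, 2.2 equiv), THF, 25 °C; Pd2(dba)3 (2.5 mol%), P(t-Bu)3 (10 mol%), 25 → 50 °C; aq NH4Cl; then t-BuOK (0.2 equiv), THF/t-BuOH, 0 °C, argon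
Reagents that add atoms: none
Why: The zinc amide turns the C2 methylene into the Reformatsky-type zinc enolate 11, a nucleophile too mild to add 5-exo to C4 of the bromoacrylate or to eliminate HBr from it; oxidative addition of the C3–Br bond to zerovalent palladium proceeds with retention of the (Z) geometry, intramolecular zinc-to-palladium transfer of the enolate carbon gives a seven-membered C,C-palladacycle of divalent palladium, and C–C reductive elimination from it joins C2 to C3. The closest known reaction type is the palladium-catalysed α-arylation and α-alkenylation of zinc ester enolates with aryl and vinyl bromides (Reformatsky–Negishi coupling), run here within one molecule. Ring B, six-membered, closes by C(sp3)–C(sp2) reductive elimination with the C3=C4 bond ending inside the new ring (formally endo), which is possible only because the (Z) alkene holds bromine on the side of ring A that carries the C2 arm. The new stereocentre C2 is set under thermodynamic control by the existing C1 centre: protonation on work-up should give a C2 mixture containing cis-12, and catalytic tert-butoxide equilibrates it through the dienolate to trans-13, in which the C1 aryl and C2 ester groups are both pseudoaxial. The step needs reductive elimination to outrun β-hydride elimination towards C1, which the bulky electron-rich P(t-Bu)3 secures, and it needs C1 to keep its configuration, which holds because the diarylmethine hydrogen is not acidic while the double bond stays at C3=C4.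

Step 6
Reactants: 13 di-tert-butyl (1R,2S)-6,7-bis(benzyloxy)-1-(2,2-dimethyl-1,3-benzodioxol-5-yl)-1,2-dihydronaphthalene-2,3-dicarboxylate
Product: 14 (1R,2S)-6,7-bis(benzyloxy)-1-(3,4-dihydroxyphenyl)-1,2-dihydronaphthalene-2,3-dicarboxylic acid
Conditions: TFA/CH2Cl2 1:1, H2O (10 equiv), 0 °C → rt, argon
Reagents that add atoms: none
Why: Acidolysis removes the two tert-butyl esters by alkyl–oxygen cleavage with loss of isobutene and hydrolyses the catechol isopropylidene ketal in the same operation, while the aryl benzyl ethers, the conjugated alkene and both stereocentres are stable to trifluoroacetic acid without a cation scavenger, so no base meets the epimerisable C2–H.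

Step 7
Reactants: 14 (1R,2S)-6,7-bis(benzyloxy)-1-(3,4-dihydroxyphenyl)-1,2-dihydronaphthalene-2,3-dicarboxylic acid
Product: 17 (1R,2S)-6,7-bis(benzyloxy)-1-(6-carboxy-2-oxo-2H-pyran-4-yl)-1,2-dihydronaphthalene-2,3-dicarboxylic acid, via seco-aldehyde 15 (not isolated), via cyclic hemiacetal 16 (not isolated)
Conditions: DOPA 4,5-dioxygenase, FeSO4 (cat.), sodium ascorbate (cat.), air; LigC dehydrogenase, NADP+ (cat.), NADPH oxidase; phosphate buffer pH 7.5, 10% DMSO, 30 °C
Reagents that add atoms: dioxygen, O=O
Why: Enzymatic extradiol ring cleavage followed by dehydrogenation, the sequence by which DOPA gives stizolobic acid and protocatechuate gives 2-pyrone-4,6-dicarboxylate: the divalent-iron dioxygenase inserts O2 into the C4'–C5' bond of the free 4-alkylcatechol (ring A is shielded as its dibenzyl ether), the 2-hydroxymuconate semialdehyde 15 closes through the C3' enol oxygen to hemiacetal 16, and NADP-dependent oxidation gives the pyranone, with C1 and C2 untouched at pH 7.5.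

Step 8
Reactants: 17 (1R,2S)-6,7-bis(benzyloxy)-1-(6-carboxy-2-oxo-2H-pyran-4-yl)-1,2-dihydronaphthalene-2,3-dicarboxylic acid
Product: 18 (1R,2S)-1-(6-carboxy-2-oxo-2H-pyran-4-yl)-6,7-dihydroxy-1,2-dihydronaphthalene-2,3-dicarboxylic acid (CNP0195322.1)
Conditions: BCl3 (10 equiv), C6HMe5 (6 equiv), CH2Cl2, −78 → −40 °C; then H2O/THF
Reagents that add atoms: none
Why: Lewis acid debenzylation with BCl3 and pentamethylbenzene as a non-basic benzyl cation trap cleaves the two aryl benzyl ethers at low temperature without touching the pyranone, the C3=C4 double bond or the two stereocentres, which hydrogenolysis or ether demethylation with BBr3 would put at risk.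

Compound list

1 | 4,5-bis(benzyloxy)-2-bromobenzaldehyde | O=Cc1cc(OCc2ccccc2)c(OCc2ccccc2)cc1Br | starting material
2 | 1,2-bis(benzyloxy)-4-bromo-5-(dimethoxymethyl)benzene | COC(OC)c1cc(OCc2ccccc2)c(OCc2ccccc2)cc1Br | intermediate
3 | tert-butyl acrylate | C=CC(=O)OC(C)(C)C | starting material
4 | tert-butyl (E)-3-[4,5-bis(benzyloxy)-2-(dimethoxymethyl)phenyl]prop-2-enoate | COC(OC)c1cc(OCc2ccccc2)c(OCc2ccccc2)cc1/C=C/C(=O)OC(C)(C)C | intermediate
5 | (2,2-dimethyl-1,3-benzodioxol-5-yl)boronic acid | CC1(C)Oc2ccc(B(O)O)cc2O1 | starting material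
6 | tert-butyl (3R)-3-[4,5-bis(benzyloxy)-2-(dimethoxymethyl)phenyl]-3-(2,2-dimethyl-1,3-benzodioxol-5-yl)propanoate | COC(OC)c1cc(OCc2ccccc2)c(OCc2ccccc2)cc1[C@H](CC(=O)OC(C)(C)C)c1ccc2OC(C)(C)Oc2c1 | intermediate (not isolated)
7 | tert-butyl (3R)-3-[4,5-bis(benzyloxy)-2-formylphenyl]-3-(2,2-dimethyl-1,3-benzodioxol-5-yl)propanoate | O=Cc1cc(OCc2ccccc2)c(OCc2ccccc2)cc1[C@H](CC(=O)OC(C)(C)C)c1ccc2OC(C)(C)Oc2c1 | intermediate
8 | tert-butyl 2-(triphenyl-λ5-phosphanylidene)acetate | CC(C)(C)OC(=O)C=P(c1ccccc1)(c1ccccc1)c1ccccc1 | starting material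
9 | tert-butyl 2-bromo-2-(triphenyl-λ5-phosphanylidene)acetate | CC(C)(C)OC(=O)C(Br)=P(c1ccccc1)(c1ccccc1)c1ccccc1 | intermediate (not isolated)
10 | tert-butyl (3R)-3-{4,5-bis(benzyloxy)-2-[(Z)-2-bromo-3-tert-butoxy-3-oxoprop-1-enyl]phenyl}-3-(2,2-dimethyl-1,3-benzodioxol-5-yl)propanoate | CC(C)(C)OC(=O)/C(Br)=C/c1cc(OCc2ccccc2)c(OCc2ccccc2)cc1[C@H](CC(=O)OC(C)(C)C)c1ccc2OC(C)(C)Oc2c1 | intermediate
11 | chlorozinc enolate of 10, metalated at C2 of the propanoate (drawn C-bound; configuration at the zinc-bearing carbon not defined) | CC(C)(C)OC(=O)/C(Br)=C/c1cc(OCc2ccccc2)c(OCc2ccccc2)cc1[C@H](C([Zn]Cl)C(=O)OC(C)(C)C)c1ccc2OC(C)(C)Oc2c1 | intermediate (not isolated)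
12 | di-tert-butyl (1R,2R)-6,7-bis(benzyloxy)-1-(2,2-dimethyl-1,3-benzodioxol-5-yl)-1,2-dihydronaphthalene-2,3-dicarboxylate (cis) | CC(C)(C)OC(=O)C1=Cc2cc(OCc3ccccc3)c(OCc3ccccc3)cc2[C@@H](c2ccc3OC(C)(C)Oc3c2)[C@H]1C(=O)OC(C)(C)C | intermediate (not isolated)
13 | di-tert-butyl (1R,2S)-6,7-bis(benzyloxy)-1-(2,2-dimethyl-1,3-benzodioxol-5-yl)-1,2-dihydronaphthalene-2,3-dicarboxylate (trans) | CC(C)(C)OC(=O)C1=Cc2cc(OCc3ccccc3)c(OCc3ccccc3)cc2[C@@H](c2ccc3OC(C)(C)Oc3c2)[C@@H]1C(=O)OC(C)(C)C | intermediate
14 | (1R,2S)-6,7-bis(benzyloxy)-1-(3,4-dihydroxyphenyl)-1,2-dihydronaphthalene-2,3-dicarboxylic acid | O=C(O)C1=Cc2cc(OCc3ccccc3)c(OCc3ccccc3)cc2[C@@H](c2ccc(O)c(O)c2)[C@@H]1C(=O)O | intermediate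
15 | (1R,2S)-6,7-bis(benzyloxy)-1-[(2Z,4E)-5-carboxy-5-hydroxy-1-oxopenta-2,4-dien-3-yl]-1,2-dihydronaphthalene-2,3-dicarboxylic acid | O=C(O)C1=Cc2cc(OCc3ccccc3)c(OCc3ccccc3)cc2[C@@H](/C(=C/C=O)/C=C(/O)C(=O)O)[C@@H]1C(=O)O | intermediate (not isolated)
16 | (1R,2S)-6,7-bis(benzyloxy)-1-(6-carboxy-2-hydroxy-2H-pyran-4-yl)-1,2-dihydronaphthalene-2,3-dicarboxylic acid (hemiacetal epimers) | O=C(O)C1=Cc2cc(OCc3ccccc3)c(OCc3ccccc3)cc2[C@@H](C2=CC(O)OC(C(=O)O)=C2)[C@@H]1C(=O)O | intermediate (not isolated)
17 | (1R,2S)-6,7-bis(benzyloxy)-1-(6-carboxy-2-oxo-2H-pyran-4-yl)-1,2-dihydronaphthalene-2,3-dicarboxylic acid | O=C(O)C1=Cc2cc(OCc3ccccc3)c(OCc3ccccc3)cc2[C@@H](c2cc(C(=O)O)oc(=O)c2)[C@@H]1C(=O)O | intermediate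
18 | (1R,2S)-1-(6-carboxy-2-oxo-2H-pyran-4-yl)-6,7-dihydroxy-1,2-dihydronaphthalene-2,3-dicarboxylic acid | O=C(O)C1=Cc2cc(O)c(O)cc2[C@@H](c2cc(C(=O)O)oc(=O)c2)[C@@H]1C(=O)O | target

Total step count: 8. Longest linear sequence: 8 steps (1 to 18).

Steps most likely to fail

1. Step 5 (key step).
 - What may go wrong: zincation of C2 that is slow or incomplete; β-hydride elimination from the palladium enolate towards C1 or protodebromination in place of reductive elimination; conjugate addition of C2 to C4 leading to an indane; migration of the double bond to C2=C3 during the equilibration, which would make C1–H acidic and erode its configuration.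
 - Fallback (polar closure of ring B at C3–C4 in place of the palladium coupling): it sets out from 6, isolated by a neutral work-up in step 3, and comes back at 13. LiN(i-Pr)2 (THF, −78 °C) and tert-butyl bromoacetate alkylate C2 and so make the C2–C3 bond by enolate alkylation, giving di-tert-butyl 2-{(R)-[4,5-bis(benzyloxy)-2-(dimethoxymethyl)phenyl](2,2-dimethyl-1,3-benzodioxol-5-yl)methyl}butanedioate F1 as a C2 mixture. Dilute HCl in THF then frees the aldehyde, di-tert-butyl 2-{(R)-[4,5-bis(benzyloxy)-2-formylphenyl](2,2-dimethyl-1,3-benzodioxol-5-yl)methyl}butanedioate F2. LiN(SiMe3)2 (THF, −78 °C) deprotonates the less hindered C3 methylene, and intramolecular aldol addition to the formyl group should give di-tert-butyl (1R)-6,7-bis(benzyloxy)-1-(2,2-dimethyl-1,3-benzodioxol-5-yl)-4-hydroxy-1,2,3,4-tetrahydronaphthalene-2,3-dicarboxylate F3. MsCl/Et3N and then DBU eliminate the C4 oxygen to the C3=C4 alkene, and the tert-butoxide equilibration of step 5 converges the C2 epimers on 13.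

2. Step 7.
 - What may go wrong: poor acceptance of the bulky C1 substituent by the dioxygenase; ring opening on the proximal side (C2'–C3') instead of C4'–C5'; slow dehydrogenation of the hemiacetal, so that the semialdehyde decays before it is oxidised.
 - Fallback (abiotic cleavage and chemical oxidation): it sets out from 14 and comes back at 17 without a new compound. FeCl2, 1,4,7-triazacyclononane and pyridine under O2 in aqueous acetonitrile, the known biomimetic extradiol cleavage of catechols, should give the same seco-aldehyde 15 and hemiacetal 16. After extraction the hemiacetal is oxidised with TEMPO (cat.) and PhI(OAc)2, a standard lactol-to-lactone oxidation, to 17. Any pyranone from cleavage on the other side of the diol is removed by chromatography.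

3. Step 8.
 - What may go wrong: incomplete debenzylation; C-benzylation of the freed catechol; poor solubility of the triacid at low temperature; loss of the polar product on work-up.
 - Fallback (reversed order of the last two operations): it sets out from 14 and comes back at 18. BCl3/C6HMe5 is applied to 14, a more robust diacid that carries no pyranone, to give (1R,2S)-1-(3,4-dihydroxyphenyl)-6,7-dihydroxy-1,2-dihydronaphthalene-2,3-dicarboxylic acid F4. The enzyme pair of step 7 then acts on F4 and gives 18 as the last step. This relies on the preference of the 4,5-dioxygenase for the pendant 4-monosubstituted catechol over the ring-fused 4,5-disubstituted catechol of ring A.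

Further compounds

F1 | step 5 | di-tert-butyl 2-{(R)-[4,5-bis(benzyloxy)-2-(dimethoxymethyl)phenyl](2,2-dimethyl-1,3-benzodioxol-5-yl)methyl}butanedioate (C2 epimers) | COC(OC)c1cc(OCc2ccccc2)c(OCc2ccccc2)cc1[C@H](C(CC(=O)OC(C)(C)C)C(=O)OC(C)(C)C)c1ccc2OC(C)(C)Oc2c1
F2 | step 5 | di-tert-butyl 2-{(R)-[4,5-bis(benzyloxy)-2-formylphenyl](2,2-dimethyl-1,3-benzodioxol-5-yl)methyl}butanedioate (C2 epimers) | O=Cc1cc(OCc2ccccc2)c(OCc2ccccc2)cc1[C@H](C(CC(=O)OC(C)(C)C)C(=O)OC(C)(C)C)c1ccc2OC(C)(C)Oc2c1
F3 | step 5 | di-tert-butyl (1R)-6,7-bis(benzyloxy)-1-(2,2-dimethyl-1,3-benzodioxol-5-yl)-4-hydroxy-1,2,3,4-tetrahydronaphthalene-2,3-dicarboxylate (mixture at C2, C3 and C4) | CC(C)(C)OC(=O)C1C(O)c2cc(OCc3ccccc3)c(OCc3ccccc3)cc2[C@@H](c2ccc3OC(C)(C)Oc3c2)C1C(=O)OC(C)(C)C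
F0 | step 7 | none | none
F4 | step 8 | (1R,2S)-1-(3,4-dihydroxyphenyl)-6,7-dihydroxy-1,2-dihydronaphthalene-2,3-dicarboxylic acid | O=C(O)C1=Cc2cc(O)c(O)cc2[C@@H](c2ccc(O)c(O)c2)[C@@H]1C(=O)O
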